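## The problem

The target 26, (2E)-3-{4-[(4S)-5-{4-[3-(furan-3-yl)propyl]furan-2-yl}-4-methylpentyl]furan-2-yl}-2-methylprop-2-enoic acid, has no fused or bridged rings: three separate furans are strung on saturated tethers. Ring A (2,4-disubstituted) carries the (E)-2-methylacrylic acid at C2. Its C4 is joined through CH2CH2CH2–CH(CH3)–CH2 to C2 of ring B (also 2,4-disubstituted), and C4 of ring B is joined through (CH2)3 to C3 of ring C. The skeleton therefore has to be assembled through four C(sp3)–C(sp2) bonds to furans, one at an α-carbon (ring B C2) and three at β-carbons. The only stereocentre is the methyl-bearing CH. It is flanked by CH2 groups and remote from every functional group, so it can neither be controlled by nor control anything else, and, being alone, it offers no diastereomers through which its enantiomeric purity could be raised later; it must be set by a reagent and then carried through steps that cannot epimerise it. All three furans are sensitive to acid, oxidants and electrophilic halogen, rings A and B share one substitution pattern and ring C has two free α-positions, so halogenation, C–H metalation or hydrogenation would not tell the rings apart; every ring-to-chain bond must come from a handle already in place, and the (E)-enoate should stay an ester until the last step. The feature that opens the molecule is the CH(CH3) carbon between the tether CH2 on the ring A side and the CH2 on ring B C2. This CH2–CH(CH3)–CH2 pattern is what results when an ethyl unit, as a configurationally defined α-oxyalkyl carbenoid, is inserted into the C–B bond of a primary boronic ester and the boron left on the new centre then takes up one further CH2.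

## Retrosynthesis

**Acid to ester.** Acid 26 is traced to its ethyl ester 25. No skeletal bond is cut. The ester is the form in which the enoate arises from the olefination and in which it tolerates an organozinc reagent. The forward step is a mild saponification that must leave the (E)-alkene and the furans alone.

**Ring A C4–CH2 bond.** Cutting the bond from ring A C4 to the tether gives the primary iodide 20, used as its organozinc 24, and the bromofuryl enoate 23. The neighbouring cut at the ring A C2–vinyl bond would mean building the acrylate on the complete molecule. The cut at C4 lets 23 come in one Wittig step from 4-bromofuran-2-carbaldehyde 21 and the stabilised ylide 22, with the E geometry settled before the fragments meet. Iodide 20 is simpler than 25 by one furan and the enoate. The forward reaction is a Negishi coupling at a β-bromofuran beside an enoate, which an alkylzinc halide does not attack.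

**Iodide to silyl ether.** Iodide 20 comes from alcohol 19 and this from silyl ether 18. These are functional-group changes only. The oxygen is the one that the tether carries from the start, and the silyl ether is the form in which this terminus passes the organolithium and palladium steps.

**Ring B C4–CH2 bond.** Silyl ether 18 is cut at ring B C4 into the 4-bromofuran 11 and the organozinc 17. Reagent 17 derives from iodide 16, alcohol 15 and finally 3-bromofuran 12 and oxetane 13 through furan-3-yllithium 14. Bromine–lithium exchange places the three-carbon tether on ring C at the carbon that carried bromine, so the two free α-positions of ring C are never asked to react. Joining rings B and C first and attaching the pair to the chain afterwards would be more convergent. It would, however, require a halogen to be placed at one α-carbon of ring B while ring C offers two unsubstituted α-carbons, and no selective way of doing this is apparent. The linear order avoids the question.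

**Ring B C2–CH2 bond.** Bromofuran 11 is cut at ring B C2 into the primary boronic ester 9 and 2,4-dibromofuran 10. Both handles of ring B are then bought in place, and the α C–Br bond is the one that reacts first with zerovalent palladium. The forward reaction is a site-selective B-alkyl Suzuki–Miyaura coupling that must not disturb the stereocentre β to boron.

**One-carbon insertion.** Boronic ester 9 is traced to the secondary boronic ester 7 by removing the CH2 between the stereocentre and boron. Forward, this is a Matteson homologation through boronate 8, in which the stereocentre migrates with retention.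

**The stereocentre.** Boronic ester 7 is cut between CH(CH3) and the tether CH2 into ethyl 2,4,6-triisopropylbenzoate 2 and the primary boronic ester 4. In the forward direction 2 is deprotonated to the chiral organolithium 5, which gives boronate complex 6 and then 7. This cut is preferred to one at the C–CH3 bond or at the bond to the ring B side because both fragments are achiral and each is made in one step. The configuration comes from the diamine alone, and boron ends up exactly where the next carbon is needed.

**Starting materials.** Ester 2 comes from 2,4,6-triisopropylbenzoic acid 1 by ethylation. Boronic ester 4 comes from allyloxy(tert-butyl)dimethylsilane 3 by terminal hydroboration.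

## Roads not taken

Alternative 1: The cut goes through ring B itself. Its C2–C3 and O–C2 bonds are undone, leaving the terminal alkyne A2 (ring A, the enoate and the stereocentre, now propargylic) and the (Z)-iodoallylic alcohol A3 (ring C and its tether). Forward, A2 and A3 would be joined with PdCl2(PPh3)2 and CuI and the coupled product cyclised in the same flask by AgOTf (5-exo attack of the hydroxyl on the alkyne, then aromatisation). The product A1 is identical with 25 and one hydrolysis from 26.
- Merits: ring B is made with an unambiguous 2,4-pattern, so no site selection on a dihalofuran and no alkylboron coupling are needed, and the two large halves meet at the very end. In convergence and in regiochemical certainty this road is better than the chosen one.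
- Weak points: the stereocentre is only relocated. A2 still needs an enantioselective entry to an α-methyl alkyne and a C(sp3)–C(sp2) coupling to ring A. A3 needs a stereodefined trisubstituted iodoalkene made in the presence of ring C. The silver-mediated closure and aromatisation must be run beside two electron-rich furans and an enoate.
- Comparison: against the better convergence the chosen plan sets purchased furans for all three rings, a stereocentre fixed in one step from achiral one-step fragments, and a lower total step count once the preparations of A2 and A3 are included.

Alternative 2: The cut is the bond between the stereocentre and the CH2 on ring B, made while that CH2 is the α-carbon of an ester. Forward, the (2R,3E)-pent-3-en-2-yl ester A5 would be enolised with KN(SiMe3)2, silylated with Me3SiCl and rearranged through a chair (Ireland–Claisen) to acid A4. The carbinol configuration is relayed to the methyl centre and the new (E)-propenyl group points towards the future ring A.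
- Merits: the configuration comes from a carbinol centre that is cheaply obtained by resolution and is passed on by a dependable suprafacial [3,3] shift, without alkyllithium, diamine or cryogenic metalation. As a way of setting the centre it is at least as robust as the lithiation of 2 and probably easier to scale.
- Weak points: they lie after the key step. The carboxyl group of A4 is only a device and has to be removed from a carbon next to a furan. The propenyl end has to lose its methyl carbon and gain ring A. The chain must then be saturated by hydrogenation of a disubstituted C=C bond in the presence of three furans and the enoate, for which no clean method is apparent.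
- Comparison: the chosen plan sets against the more rugged key step that its boron stays useful. The atom leaving the stereocentre is replaced by the very CH2 the target needs, with nothing to excise and no alkene to reduce.

Alternative 3: Here ring A is the last ring made. The bond from ring A C2 to the vinyl carbon is cut and ring A is traced to the 4-substituted butenolide A7, which already holds the stereocentre and rings B and C; the (E)-iodoalkene A8 is the side-chain donor. Forward, A8 would be lithiated with t-BuLi, transmetalated with CeCl3 and added to the lactone carbonyl of A7. Acidic work-up would expel water and aromatise to the silyl ether A6.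
- Merits: the 2,4-pattern of ring A is guaranteed by construction, the alkene geometry is fixed in A8 before the union, and no palladium coupling at a β-bromofuran carrying an enoate is needed. In this last respect it is safer than step 12.
- Weak points: A7 contains the whole chain, so the stereocentre and both bonds to ring B must still be made by other means, and a butenolide has to be built on top. After A6 three more operations follow (desilylation and a two-stage oxidation to 26), the last of them with oxidants to which furans are not indifferent.
- Comparison: the chosen plan reaches the acid oxidation level directly through 23 and ends with a hydrolysis. It accepts in exchange the risk of the final Negishi coupling.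

Key step: step 3

Remark: the sense of induction is taken from the established course of sparteine-mediated α-deprotonation of O-alkyl esters and carbamates, in which the (−)-diamine removes the pro-S proton; the (S) centre of 26 therefore calls for (+)-sparteine, and (+)-sparteine and 2,4-dibromofuran 10 are taken to be purchasable.

## Route

Step 1
Reactants: 1 2,4,6-triisopropylbenzoic acid
Product: 2 ethyl 2,4,6-triisopropylbenzoate
Conditions: EtI, K2CO3, DMF, 50 °C
Reagents that add atoms: iodoethane, CCI
Why: O-alkylation of the carboxylate (SN2 at the ethyl group) bypasses the shielded carbonyl carbon, at which acid-catalysed esterification fails.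

Step 2
Reactants: 3 allyloxy(tert-butyl)dimethylsilane
Product: 4 tert-butyldimethyl[3-(4,4,5,5-tetramethyl-1,3,2-dioxaborolan-2-yl)propoxy]silane
Conditions: HBpin, [Ir(cod)Cl]2 (cat.), dppm (cat.), CH2Cl2, rt
Reagents that add atoms: pinacolborane, [H]B1OC(C)(C)C(C)(C)O1
Why: Iridium-catalysed hydroboration of a terminal alkene places boron at the terminal carbon, and the silyl ether is inert to the conditions.

Step 3
Reactants: 2 ethyl 2,4,6-triisopropylbenzoate; 4 tert-butyldimethyl[3-(4,4,5,5-tetramethyl-1,3,2-dioxaborolan-2-yl)propoxy]silane
Product: 7 tert-butyldimethyl{[(4S)-4-(4,4,5,5-tetramethyl-1,3,2-dioxaborolan-2-yl)pentyl]oxy}silane, via (1R)-1-lithioethyl 2,4,6-triisopropylbenzoate 5 (not isolated), via lithium boronate complex 6 (not isolated)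
Conditions: s-BuLi, (+)-sparteine, Et2O, −78 °C; then 4, −78 °C; then warm to 35 °C
Reagents that add atoms: none
Why: Lithiation–borylation, a stereospecific 1,2-metallate rearrangement of a boronate complex, is the reagent-controlled relative of the Matteson homologation and a known reaction of primary pinacol boronic esters. s-BuLi bound to (+)-sparteine removes the pro-R proton of the O–CH2 group of 2; the flanking isopropyl groups shield the carbonyl and block ortho-metalation, and the dipole-stabilised organolithium 5 keeps its configuration at −78 °C. 5 attacks the vacant orbital on boron of the unhindered ester 4 with retention to give 6, and on warming the 3-silyloxypropyl group shifts from boron to carbon anti to the departing benzoate, that is with inversion at carbon, which forms the C–C bond between the new stereocentre and the tether CH2 and leaves boron on the stereocentre. No ring is closed. The (S) configuration of 7 is decided only by the diamine in the deprotonation, because addition to boron and migration are both stereospecific; 4 carries no stereochemical information and need not direct anything. The step needs enantiotopic proton selection, which the sparteine complex provides, and single insertion, which follows from the order of events: complexation is fast at −78 °C whereas migration begins only on warming, when surplus 5 has decomposed, and 7 is more hindered than 4. The silyl ether oxygen is three carbons from boron, too far to be expelled from 6, and its bulky silyl group keeps it from competing for lithium.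

Step 4
Reactants: 7 tert-butyldimethyl{[(4S)-4-(4,4,5,5-tetramethyl-1,3,2-dioxaborolan-2-yl)pentyl]oxy}silane
Product: 9 tert-butyldimethyl{[(4R)-4-methyl-5-(4,4,5,5-tetramethyl-1,3,2-dioxaborolan-2-yl)pentyl]oxy}silane, via lithium chloromethyl boronate complex 8 (not isolated)
Conditions: BrCH2Cl, n-BuLi, Et2O, −78 °C → rt
Reagents that add atoms: bromochloromethane, ClCBr
Why: Matteson homologation: ClCH2Li made in the flask adds to boron and the secondary alkyl group migrates to CH2 with retention while chloride leaves, so the spatial arrangement at the stereocentre is unchanged (the descriptor becomes R only because the priorities change).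

Step 5
Reactants: 9 tert-butyldimethyl{[(4R)-4-methyl-5-(4,4,5,5-tetramethyl-1,3,2-dioxaborolan-2-yl)pentyl]oxy}silane; 10 2,4-dibromofuran
Product: 11 {[(4S)-5-(4-bromofuran-2-yl)-4-methylpentyl]oxy}(tert-butyl)dimethylsilane
Conditions: 10 (excess), Pd(OAc)2 (cat.), RuPhos (cat.), K3PO4, toluene/H2O, 80 °C
Reagents that add atoms: none
Why: B-alkyl Suzuki–Miyaura coupling of a primary pinacol boronic ester; zerovalent palladium inserts into the α C–Br bond (C2) of 10 in preference to the β C–Br bond and the excess of 10 holds back a second coupling, while the bulky biarylphosphine makes reductive elimination faster than β-hydride elimination, so the adjacent stereocentre is not touched.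

Step 6
Reactants: 12 3-bromofuran; 13 oxetane
Product: 15 3-(furan-3-yl)propan-1-ol, via furan-3-yllithium 14 (not isolated)
Conditions: n-BuLi, THF, −78 °C; then 13, BF3·OEt2, −78 °C
Reagents that add atoms: none
Why: Bromine–lithium exchange followed by ring opening of the BF3-activated oxetane by the organolithium (SN2 at CH2); holding −78 °C keeps 14 from isomerising to the 2-lithio species, so the tether is attached only at C3.

Step 7
Reactants: 15 3-(furan-3-yl)propan-1-ol
Product: 16 3-(3-iodopropyl)furan
Conditions: I2, PPh3, imidazole, CH2Cl2, 0 °C → rt
Reagents that add atoms: iodine, II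
Why: Appel-type iodination of a primary alcohol through the alkoxyphosphonium salt; the buffered, non-acidic medium spares the furan.

Step 8
Reactants: 16 3-(3-iodopropyl)furan; 11 {[(4S)-5-(4-bromofuran-2-yl)-4-methylpentyl]oxy}(tert-butyl)dimethylsilane
Product: 18 tert-butyl{[(4S)-5-{4-[3-(furan-3-yl)propyl]furan-2-yl}-4-methylpentyl]oxy}dimethylsilane, via [3-(furan-3-yl)propyl]zinc iodide 17 (not isolated)
Conditions: Zn dust, LiCl, THF, 40 °C; then 11, Pd(OAc)2 (cat.), SPhos (cat.), THF, 50 °C
Reagents that add atoms: none
Why: Zinc insertion into the primary iodide and Negishi coupling at the remaining β C–Br bond of ring B; the alkylzinc halide tolerates the silyl ether and both furans, and the electron-rich phosphine drives oxidative addition into the electron-rich bromofuran.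

Step 9
Reactants: 18 tert-butyl{[(4S)-5-{4-[3-(furan-3-yl)propyl]furan-2-yl}-4-methylpentyl]oxy}dimethylsilane
Product: 19 (4S)-5-{4-[3-(furan-3-yl)propyl]furan-2-yl}-4-methylpentan-1-ol
Conditions: Bu4NF, THF, 0 °C → rt
Reagents that add atoms: none
Why: Fluoride-induced cleavage of the silyl ether; no acid is involved and the furans are unaffected.

Step 10
Reactants: 19 (4S)-5-{4-[3-(furan-3-yl)propyl]furan-2-yl}-4-methylpentan-1-ol
Product: 20 4-[3-(furan-3-yl)propyl]-2-[(2S)-5-iodo-2-methylpentyl]furan
Conditions: I2, PPh3, imidazole, CH2Cl2, 0 °C
Reagents that add atoms: iodine, II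
Why: Appel-type iodination as in step 7; the stereocentre is three carbons from the reacting carbon and is not involved.

Step 11
Reactants: 21 4-bromofuran-2-carbaldehyde; 22 ethyl 2-(triphenyl-λ5-phosphanylidene)propanoate
Product: 23 ethyl (2E)-3-(4-bromofuran-2-yl)-2-methylprop-2-enoate
Conditions: toluene, 80 °C
Reagents that add atoms: none
Why: Wittig olefination with a stabilised α-methyl ylide, which gives the trisubstituted enoate with the furyl group trans to the ester (E).

Step 12
Reactants: 20 4-[3-(furan-3-yl)propyl]-2-[(2S)-5-iodo-2-methylpentyl]furan; 23 ethyl (2E)-3-(4-bromofuran-2-yl)-2-methylprop-2-enoate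
Product: 25 ethyl (2E)-3-{4-[(4S)-5-{4-[3-(furan-3-yl)propyl]furan-2-yl}-4-methylpentyl]furan-2-yl}-2-methylprop-2-enoate, via {(4S)-5-{4-[3-(furan-3-yl)propyl]furan-2-yl}-4-methylpentyl}zinc iodide 24 (not isolated)
Conditions: Zn dust, LiCl, THF, 40 °C; then 23, Pd(OAc)2 (cat.), SPhos (cat.), THF, 50 °C
Reagents that add atoms: none
Why: Negishi coupling of a primary alkylzinc iodide with the β-bromofuran of ring A; alkylzinc halides add neither to the ester nor in conjugate fashion to the enoate, and the alkene geometry is not affected.

Step 13
Reactants: 25 ethyl (2E)-3-{4-[(4S)-5-{4-[3-(furan-3-yl)propyl]furan-2-yl}-4-methylpentyl]furan-2-yl}-2-methylprop-2-enoate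
Product: 26 (2E)-3-{4-[(4S)-5-{4-[3-(furan-3-yl)propyl]furan-2-yl}-4-methylpentyl]furan-2-yl}-2-methylprop-2-enoic acid
Conditions: LiOH, THF/MeOH/H2O, rt; then cold dilute HCl to pH 4
Reagents that add atoms: lithium hydroxide (hydroxide oxygen), [Li+].[OH-]
Why: Saponification by acyl–oxygen cleavage; the conjugated, α-substituted enoate keeps its E geometry, and brief acidification at pH 4 in the cold does not harm the furans.

## Compound list

1 | 2,4,6-triisopropylbenzoic acid | CC(C)c1cc(C(C)C)c(C(=O)O)c(C(C)C)c1 | starting material
2 | ethyl 2,4,6-triisopropylbenzoate | CCOC(=O)c1c(C(C)C)cc(C(C)C)cc1C(C)C | intermediate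
3 | allyloxy(tert-butyl)dimethylsilane | C=CCO[Si](C)(C)C(C)(C)C | starting material
4 | tert-butyldimethyl[3-(4,4,5,5-tetramethyl-1,3,2-dioxaborolan-2-yl)propoxy]silane | CC(C)(C)[Si](C)(C)OCCCB1OC(C)(C)C(C)(C)O1 | intermediate
5 | (1R)-1-lithioethyl 2,4,6-triisopropylbenzoate, formed as its (+)-sparteine complex | C[C@H](OC(=O)c1c(C(C)C)cc(C(C)C)cc1C(C)C)[Li] | intermediate
6 | lithium [3-(tert-butyldimethylsilyloxy)propyl][(1R)-1-(2,4,6-triisopropylbenzoyloxy)ethyl](pinacolato)borate | [Li+].C[C@H](OC(=O)c1c(C(C)C)cc(C(C)C)cc1C(C)C)[B-]1(CCCO[Si](C)(C)C(C)(C)C)OC(C)(C)C(C)(C)O1 | intermediate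
7 | tert-butyldimethyl{[(4S)-4-(4,4,5,5-tetramethyl-1,3,2-dioxaborolan-2-yl)pentyl]oxy}silane | CC(C)(C)[Si](C)(C)OCCC[C@H](C)B1OC(C)(C)C(C)(C)O1 | intermediate
8 | lithium (chloromethyl)[(2S)-5-(tert-butyldimethylsilyloxy)pentan-2-yl](pinacolato)borate | [Li+].CC(C)(C)[Si](C)(C)OCCC[C@H](C)[B-]1(CCl)OC(C)(C)C(C)(C)O1 | intermediate
9 | tert-butyldimethyl{[(4R)-4-methyl-5-(4,4,5,5-tetramethyl-1,3,2-dioxaborolan-2-yl)pentyl]oxy}silane | CC(C)(C)[Si](C)(C)OCCC[C@H](C)CB1OC(C)(C)C(C)(C)O1 | intermediate
10 | 2,4-dibromofuran | Brc1cc(Br)co1 | starting material
11 | {[(4S)-5-(4-bromofuran-2-yl)-4-methylpentyl]oxy}(tert-butyl)dimethylsilane | CC(C)(C)[Si](C)(C)OCCC[C@H](C)Cc1cc(Br)co1 | intermediate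
12 | 3-bromofuran | Brc1ccoc1 | starting material
13 | oxetane | C1COC1 | starting material
14 | furan-3-yllithium | [Li]c1ccoc1 | intermediate
15 | 3-(furan-3-yl)propan-1-ol | OCCCc1ccoc1 | intermediate
16 | 3-(3-iodopropyl)furan | ICCCc1ccoc1 | intermediate
17 | [3-(furan-3-yl)propyl]zinc iodide | I[Zn]CCCc1ccoc1 | intermediate
18 | tert-butyl{[(4S)-5-{4-[3-(furan-3-yl)propyl]furan-2-yl}-4-methylpentyl]oxy}dimethylsilane | CC(C)(C)[Si](C)(C)OCCC[C@H](C)Cc1cc(CCCc2ccoc2)co1 | intermediate
19 | (4S)-5-{4-[3-(furan-3-yl)propyl]furan-2-yl}-4-methylpentan-1-ol | OCCC[C@H](C)Cc1cc(CCCc2ccoc2)co1 | intermediate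
20 | 4-[3-(furan-3-yl)propyl]-2-[(2S)-5-iodo-2-methylpentyl]furan | ICCC[C@H](C)Cc1cc(CCCc2ccoc2)co1 | intermediate
21 | 4-bromofuran-2-carbaldehyde | O=Cc1cc(Br)co1 | starting material
22 | ethyl 2-(triphenyl-λ5-phosphanylidene)propanoate | CCOC(=O)C(C)=P(c1ccccc1)(c1ccccc1)c1ccccc1 | starting material
23 | ethyl (2E)-3-(4-bromofuran-2-yl)-2-methylprop-2-enoate | C/C(=C\c1cc(Br)co1)C(=O)OCC | intermediate
24 | {(4S)-5-{4-[3-(furan-3-yl)propyl]furan-2-yl}-4-methylpentyl}zinc iodide | I[Zn]CCC[C@H](C)Cc1cc(CCCc2ccoc2)co1 | intermediate
25 | ethyl (2E)-3-{4-[(4S)-5-{4-[3-(furan-3-yl)propyl]furan-2-yl}-4-methylpentyl]furan-2-yl}-2-methylprop-2-enoate | C/C(=C\c1cc(CCC[C@H](C)Cc2cc(CCCc3ccoc3)co2)co1)C(=O)OCC | intermediate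
26 | (2E)-3-{4-[(4S)-5-{4-[3-(furan-3-yl)propyl]furan-2-yl}-4-methylpentyl]furan-2-yl}-2-methylprop-2-enoic acid | C/C(=C\c1cc(CCC[C@H](C)Cc2cc(CCCc3ccoc3)co2)co1)C(=O)O | target

## Step count and least certain steps

Total: 13 steps. Longest linear sequence: 9 steps (steps 2, 3, 4, 5, 8, 9, 10, 12 and 13 from 3; the sequence from 1 through step 1 has the same length).

**Step 3 (key step).** Imperfect discrimination between the two enantiotopic protons, or partial loss of configuration of the organolithium before it is captured by boron, would lower the enantiomeric purity. Nothing later in the route can repair this, because no second stereocentre is present. Incomplete capture or sluggish migration would leave unchanged 4, which is hard to separate from 7. Fallback: setting out from 2, the same deprotonation is quenched with Me3SnCl to give (1R)-1-(trimethylstannyl)ethyl 2,4,6-triisopropylbenzoate F1, a solid that can be recrystallised to enantiomeric homogeneity. Tin–lithium exchange with n-BuLi in Et2O at −78 °C then regenerates 5 with retention and free of diamine. Addition of 4 and warming lead through 6 back to the route at 7. The configuration is then set and purified in an isolable reagent, separately from the C–C bond formation.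

**Step 5.** Transmetalation of a β-branched primary pinacol boronic ester is slow. Protodeboronation, β-hydride elimination next to the stereocentre, or a second coupling at C4 of ring B may then compete. Fallback: setting out from 9, oxidation with NaOH/H2O2 gives (2S)-5-[(tert-butyldimethylsilyl)oxy]-2-methylpentan-1-ol F2. Iodination (I2, PPh3, imidazole) gives tert-butyl{[(4S)-5-iodo-4-methylpentyl]oxy}dimethylsilane F3. Zinc insertion (Zn, LiCl, THF) gives {(2S)-5-[(tert-butyldimethylsilyl)oxy]-2-methylpentyl}zinc iodide F4. Negishi coupling of F4 with 10 under PdCl2(dppf) catalysis, again at the more reactive α C–Br bond, comes back to the route at 11.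

**Step 12.** Oxidative addition into the β C–Br bond of 23 may be slow enough for the valuable organozinc 24 to be lost by protonation or homocoupling, and zinc insertion into 20 may be incomplete. Fallback: setting out from 20, iodine–lithium exchange with t-BuLi (Et2O, −78 °C) and capture with 9-methoxy-9-borabicyclo[3.3.1]nonane give lithium 9-{(4S)-5-{4-[3-(furan-3-yl)propyl]furan-2-yl}-4-methylpentyl}-9-methoxy-9-boranuidabicyclo[3.3.1]nonane F7. This borate is coupled with 23 in a B-alkyl Suzuki–Miyaura reaction (PdCl2(dppf), aqueous K3PO4, DMF) and returns to the route at 25.

**Step 8.** The electron-rich β-bromofuran 11 may undergo oxidative addition slowly, so that 17 is consumed by protonation or homocoupling before it couples. Fallback: setting out from 12, coupling with allylboronic acid pinacol ester (Pd(PPh3)4, CsF, THF, reflux) gives 3-(prop-2-en-1-yl)furan F5. Hydroboration with 9-BBN gives 9-[3-(furan-3-yl)propyl]-9-borabicyclo[3.3.1]nonane F6. B-alkyl Suzuki–Miyaura coupling of F6 with 11 (PdCl2(dppf), aqueous K3PO4, THF/DMF) comes back to the route at 18.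

## Further compounds

F1 | step 3 | (1R)-1-(trimethylstannyl)ethyl 2,4,6-triisopropylbenzoate | C[C@H](OC(=O)c1c(C(C)C)cc(C(C)C)cc1C(C)C)[Sn](C)(C)C
F2 | step 5 | (2S)-5-[(tert-butyldimethylsilyl)oxy]-2-methylpentan-1-ol | CC(C)(C)[Si](C)(C)OCCC[C@H](C)CO
F3 | step 5 | tert-butyl{[(4S)-5-iodo-4-methylpentyl]oxy}dimethylsilane | CC(C)(C)[Si](C)(C)OCCC[C@H](C)CI
F4 | step 5 | {(2S)-5-[(tert-butyldimethylsilyl)oxy]-2-methylpentyl}zinc iodide | CC(C)(C)[Si](C)(C)OCCC[C@H](C)C[Zn]I
F5 | step 8 | 3-(prop-2-en-1-yl)furan | C=CCc1ccoc1
F6 | step 8 | 9-[3-(furan-3-yl)propyl]-9-borabicyclo[3.3.1]nonane | B1(CCCc2ccoc2)C2CCCC1CCC2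
F7 | step 12 | lithium 9-{(4S)-5-{4-[3-(furan-3-yl)propyl]furan-2-yl}-4-methylpentyl}-9-methoxy-9-boranuidabicyclo[3.3.1]nonane | [Li+].CO[B-]1(CCC[C@H](C)Cc2cc(CCCc3ccoc3)co2)C2CCCC1CCC2
A1 | alternative 1 | ethyl (2E)-3-{4-[(4S)-5-{4-[3-(furan-3-yl)propyl]furan-2-yl}-4-methylpentyl]furan-2-yl}-2-methylprop-2-enoate (identical with 25) | C/C(=C\c1cc(CCC[C@H](C)Cc2cc(CCCc3ccoc3)co2)co1)C(=O)OCC
A2 | alternative 1 | ethyl (2E)-2-methyl-3-{4-[(4S)-4-methylhex-5-yn-1-yl]furan-2-yl}prop-2-enoate | C/C(=C\c1cc(CCC[C@H](C)C#C)co1)C(=O)OCC
A3 | alternative 1 | (2Z)-5-(furan-3-yl)-2-(iodomethylidene)pentan-1-ol | OC/C(CCCc1ccoc1)=C\I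
A4 | alternative 2 | (3S,4E)-2-{4-[3-(furan-3-yl)propyl]furan-2-yl}-3-methylhex-4-enoic acid (either epimer at C2) | C/C=C/[C@H](C)C(C(=O)O)c1cc(CCCc2ccoc2)co1
A5 | alternative 2 | (2R,3E)-pent-3-en-2-yl {4-[3-(furan-3-yl)propyl]furan-2-yl}acetate | C/C=C/[C@@H](C)OC(=O)Cc1cc(CCCc2ccoc2)co1
A6 | alternative 3 | tert-butyl{[(2E)-3-{4-[(4S)-5-{4-[3-(furan-3-yl)propyl]furan-2-yl}-4-methylpentyl]furan-2-yl}-2-methylprop-2-en-1-yl]oxy}dimethylsilane | C/C(=C\c1cc(CCC[C@H](C)Cc2cc(CCCc3ccoc3)co2)co1)CO[Si](C)(C)C(C)(C)C
A7 | alternative 3 | 4-[(4S)-5-{4-[3-(furan-3-yl)propyl]furan-2-yl}-4-methylpentyl]furan-2(5H)-one | O=C1C=C(CCC[C@H](C)Cc2cc(CCCc3ccoc3)co2)CO1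
A8 | alternative 3 | tert-butyl{[(2E)-3-iodo-2-methylprop-2-en-1-yl]oxy}dimethylsilane | C/C(=C\I)CO[Si](C)(C)C(C)(C)C
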